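**Strategy.** Everything rests on reading the cyclohexenone ring (C5–C10 of the 2-oxaspiro[4.5]decane core; C6 ketone, C7=C8, C9 acetoxy carbon, C10 methylene) as a dehydrated 1,5-keto aldehyde: C9 is the α-carbon of a latent C8 aldehyde, so C9–C10 is a Michael bond and C7=C8 an aldol condensation. One amine-catalysed Michael/aldol condensation of but-3-en-2-one with achiral (silyloxy)acetaldehyde closes this ring and sets C9 by catalyst control. C9 then directs an anti aldol with a dienal (C1) and a bromoacetate alkylation (quaternary C5); lactonisation, acetylation and a closing cross-metathesis finish the side chain.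

Key step: step 1

Remark: C1–C10 are the target's 2-oxaspiro[4.5]decane locants (C1 lactone carbinol carbon, O2, C3 lactone carbonyl, C4 lactone CH2, C5 spiro carbon, C6 ketone, C7=C8, C9 acetoxy carbon, C10 ring CH2). Compounds 1, 2, 6, 14 and 20 and both enantiomers of the prolinol catalyst are taken as commercially available.

**Step 1**
Reactants: 1 but-3-en-2-one; 2 2-[(tert-butyldimethylsilyl)oxy]acetaldehyde
Product: 5 (4S)-4-[(tert-butyldimethylsilyl)oxy]cyclohex-2-en-1-one, via keto aldehyde 3 (not isolated), via aldol 4 (not isolated)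
Conditions: (R)-2-[diphenyl(trimethylsilyloxy)methyl]pyrrolidine (10 mol%), catechol (20 mol%), CH2Cl2, 4 °C; then Bn2NH·CF3CO2H (30 mol%), toluene, 45 °C
Reagents that add atoms: none
Why: The pyrrolidine condenses with aldehyde 2 to an E enamine, whose face remote from the diphenyl(silyloxy)methyl group adds to the β-carbon of 1 and gives keto aldehyde 3 after hydrolysis (C9–C10 bond). The ammonium salt then turns the methyl ketone of 3 into its enamine or enol, which attacks the aldehyde carbon in a 6-(enolexo)-exo-trig aldol to give 4, and loss of water gives enone 5 (C7=C8 bond). The closest known reaction type is the enamine-catalysed Michael addition of aldehydes to but-3-en-2-one followed by aldol condensation to 4-substituted cyclohex-2-enones (organocatalytic Robinson-type annulation). The single new stereocentre, the silyloxy carbon of 5 (later C9), is set by the catalyst: the (R)-configured pyrrolidine should deliver the (S)-α-silyloxy aldehyde. The step needs enamine formation at the aldehyde and not at the ketone of 1, a single ring-closure mode and survival of the α-stereocentre; the first follows from the faster condensation of amines with aldehydes, the second because only attack of the methyl ketone on the aldehyde gives a six-membered ring, and the third from closing under buffered weakly acidic conditions in which dehydration removes the enolisable aldehyde.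

**Step 2**
Reactants: 6 pent-1-en-4-yne
Product: 9 (2E)-3-methylhexa-2,5-dien-1-ol, via alkenylalane 7 (not isolated), via lithium alanate 8 (not isolated)
Conditions: Me3Al (2 equiv), Cp2ZrCl2 (0.25 equiv), CH2Cl2, 0 °C to rt; volatiles removed; n-BuLi, THF/hexane, −78 to 0 °C; (CH2O)n, rt; aq HCl
Reagents that add atoms: trimethylaluminium C[Al](C)C; formaldehyde (from paraformaldehyde) C=O
Why: The zirconium-catalysed carboalumination of a terminal alkyne (Negishi carboalumination) adds methyl and aluminium syn with methyl on the internal carbon and leaves the monosubstituted alkene alone, and alanate 8 attacks formaldehyde with retention, so the E trisubstituted alkene of the side chain is fixed here.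

**Step 3**
Reactants: 9 (2E)-3-methylhexa-2,5-dien-1-ol
Product: 10 (2E)-3-methylhexa-2,5-dienal
Conditions: MnO2 (15 equiv), CH2Cl2, rt
Reagents that add atoms: none
Why: Allylic oxidation with MnO2 is selective for the primary allylic alcohol and is neutral, so the E geometry and the unconjugated position of the terminal alkene should be kept.

**Step 4**
Reactants: 5 (4S)-4-[(tert-butyldimethylsilyl)oxy]cyclohex-2-en-1-one; 10 (2E)-3-methylhexa-2,5-dienal
Product: 12 (4S,6R)-4-[(tert-butyldimethylsilyl)oxy]-6-[(1R,2E)-1-hydroxy-3-methylhexa-2,5-dien-1-yl]cyclohex-2-en-1-one, via lithium dienolate 11 (not isolated)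
Conditions: LiN(iPr)2 (1.05 equiv), THF, −78 °C; 10, −78 °C; AcOH, −78 °C
Reagents that add atoms: none
Why: Kinetic α'-deprotonation of enone 5 gives cross-conjugated dienolate 11, which should add 1,2 to enal 10 (lithium aldol addition) on the ring face anti to the pseudoaxial silyloxy group and, being a ring-locked E enolate, through a Zimmerman–Traxler chair with the dienyl group equatorial, which gives the anti aldol and so sets C1 as R relative to C9; the new ring centre is re-enolised in step 6 and need not be kept.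

**Step 5**
Reactants: 12 (4S,6R)-4-[(tert-butyldimethylsilyl)oxy]-6-[(1R,2E)-1-hydroxy-3-methylhexa-2,5-dien-1-yl]cyclohex-2-en-1-one
Product: 13 (4S,6R)-4-[(tert-butyldimethylsilyl)oxy]-6-[(1R,2E)-3-methyl-1-[(triethylsilyl)oxy]hexa-2,5-dien-1-yl]cyclohex-2-en-1-one
Conditions: Et3SiCl, imidazole, DMF, 0 °C
Reagents that add atoms: chlorotriethylsilane CC[Si](Cl)(CC)CC
Why: Imidazole-promoted silylation of the secondary allylic alcohol (silyl ether formation) blocks retro-aldol cleavage and leaves only a poor β-leaving group next to the carbon that is enolised in step 6, without touching a stereocentre.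

**Step 6**
Reactants: 13 (4S,6R)-4-[(tert-butyldimethylsilyl)oxy]-6-[(1R,2E)-3-methyl-1-[(triethylsilyl)oxy]hexa-2,5-dien-1-yl]cyclohex-2-en-1-one; 14 methyl bromoacetate
Product: 16 methyl 2-[(1R,5S)-5-[(tert-butyldimethylsilyl)oxy]-1-[(1R,2E)-3-methyl-1-[(triethylsilyl)oxy]hexa-2,5-dien-1-yl]-2-oxocyclohex-3-en-1-yl]acetate, via lithium enolate 15 (not isolated)
Conditions: LiN(iPr)2 (1.1 equiv), THF, −78 °C; 14, DMPU, −78 to −40 °C
Reagents that add atoms: none
Why: Deprotonation of the remaining α'-hydrogen gives tetrasubstituted enolate 15, which should be alkylated on carbon by the α-bromo ester (ketone enolate alkylation) on the face anti to the C9 silyloxy group, the same face that is anti to the side-chain triethylsilyloxy group when its carbinol hydrogen eclipses the enolate oxygen to minimise allylic strain, so that the quaternary C5 is formed as R with the acetate arm trans to the C9 oxygen.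

**Step 7**
Reactants: 16 methyl 2-[(1R,5S)-5-[(tert-butyldimethylsilyl)oxy]-1-[(1R,2E)-3-methyl-1-[(triethylsilyl)oxy]hexa-2,5-dien-1-yl]-2-oxocyclohex-3-en-1-yl]acetate
Product: 18 (1R,5R,9S)-9-hydroxy-1-[(1E)-2-methylpenta-1,4-dien-1-yl]-2-oxaspiro[4.5]dec-7-ene-3,6-dione, via diol ester 17 (not isolated)
Conditions: HF·pyridine, pyridine, THF, 0 °C to rt
Reagents that add atoms: none
Why: HF·pyridine cleaves both silyl ethers (fluoride desilylation) and the freed C1 hydroxyl, held next to the ester by the quaternary C5, should close the γ-lactone by 5-exo-trig acyl substitution, whereas the C9 hydroxyl is trans to the acetate arm and cannot reach it; all three stereocentres are kept.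

**Step 8**
Reactants: 18 (1R,5R,9S)-9-hydroxy-1-[(1E)-2-methylpenta-1,4-dien-1-yl]-2-oxaspiro[4.5]dec-7-ene-3,6-dione
Product: 19 (1R,5R,9S)-1-[(1E)-2-methylpenta-1,4-dien-1-yl]-3,6-dioxo-2-oxaspiro[4.5]dec-7-en-9-yl acetate
Conditions: Ac2O, pyridine, DMAP (cat.), CH2Cl2, 0 °C
Reagents that add atoms: acetic anhydride CC(=O)OC(C)=O
Why: Nucleophile-catalysed acylation of the only free hydroxyl gives the acetate with retention at C9 under conditions too mild to enolise the enone or open the lactone.

**Step 9**
Reactants: 19 (1R,5R,9S)-1-[(1E)-2-methylpenta-1,4-dien-1-yl]-3,6-dioxo-2-oxaspiro[4.5]dec-7-en-9-yl acetate; 20 2-methylbut-3-en-2-ol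
Product: 21 (1R,5R,9S)-1-[(1E,4E)-6-hydroxy-2,6-dimethylhepta-1,4-dien-1-yl]-3,6-dioxo-2-oxaspiro[4.5]dec-7-en-9-yl acetate (the target)
Conditions: second-generation Hoveyda–Grubbs catalyst (5 mol%), 20 (10 equiv), CH2Cl2, 40 °C
Reagents that add atoms: none
Why: Ruthenium-catalysed olefin cross-metathesis joins the monosubstituted alkene of 19 to excess 2-methylbut-3-en-2-ol, a partner that dimerises slowly, and should give the E disubstituted alkene under thermodynamic control while the trisubstituted alkene, the electron-poor ring alkene and the tertiary alcohol stay untouched.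

**Compound list**

1 | but-3-en-2-one | CC(=O)C=C | starting material
2 | 2-[(tert-butyldimethylsilyl)oxy]acetaldehyde | CC(C)(C)[Si](C)(C)OCC=O | starting material
3 | (2S)-2-[(tert-butyldimethylsilyl)oxy]-5-oxohexanal | CC(C)(C)[Si](C)(C)O[C@@H](CCC(C)=O)C=O | intermediate
4 | (4S)-4-[(tert-butyldimethylsilyl)oxy]-3-hydroxycyclohexan-1-one (both C3 epimers) | CC(C)(C)[Si](C)(C)O[C@@H]1C(O)CC(=O)CC1 | intermediate
5 | (4S)-4-[(tert-butyldimethylsilyl)oxy]cyclohex-2-en-1-one | CC(C)(C)[Si](C)(C)O[C@@H]1C=CC(=O)CC1 | intermediate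
6 | pent-1-en-4-yne | C=CCC#C | starting material
7 | dimethyl[(1E)-2-methylpenta-1,4-dien-1-yl]alumane | C[Al](C)/C=C(\C)CC=C | intermediate
8 | lithium butyl(dimethyl)[(1E)-2-methylpenta-1,4-dien-1-yl]aluminate | [Li+].CCCC[Al-](C)(C)/C=C(\C)CC=C | intermediate
9 | (2E)-3-methylhexa-2,5-dien-1-ol | OC/C=C(\C)CC=C | intermediate
10 | (2E)-3-methylhexa-2,5-dienal | O=C/C=C(\C)CC=C | intermediate
11 | lithium (4S)-4-[(tert-butyldimethylsilyl)oxy]cyclohexa-1,5-dien-1-olate | CC(C)(C)[Si](C)(C)O[C@@H]1C=CC(O[Li])=CC1 | intermediate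
12 | (4S,6R)-4-[(tert-butyldimethylsilyl)oxy]-6-[(1R,2E)-1-hydroxy-3-methylhexa-2,5-dien-1-yl]cyclohex-2-en-1-one | CC(C)(C)[Si](C)(C)O[C@@H]1C=CC(=O)[C@@H]([C@H](O)/C=C(\C)CC=C)C1 | intermediate
13 | (4S,6R)-4-[(tert-butyldimethylsilyl)oxy]-6-[(1R,2E)-3-methyl-1-[(triethylsilyl)oxy]hexa-2,5-dien-1-yl]cyclohex-2-en-1-one | CC(C)(C)[Si](C)(C)O[C@@H]1C=CC(=O)[C@@H]([C@H](O[Si](CC)(CC)CC)/C=C(\C)CC=C)C1 | intermediate
14 | methyl bromoacetate | COC(=O)CBr | starting material
15 | lithium (4S)-4-[(tert-butyldimethylsilyl)oxy]-2-[(1R,2E)-3-methyl-1-[(triethylsilyl)oxy]hexa-2,5-dien-1-yl]cyclohexa-1,5-dien-1-olate | CC(C)(C)[Si](C)(C)O[C@@H]1C=CC(O[Li])=C([C@H](O[Si](CC)(CC)CC)/C=C(\C)CC=C)C1 | intermediate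
16 | methyl 2-[(1R,5S)-5-[(tert-butyldimethylsilyl)oxy]-1-[(1R,2E)-3-methyl-1-[(triethylsilyl)oxy]hexa-2,5-dien-1-yl]-2-oxocyclohex-3-en-1-yl]acetate | CC(C)(C)[Si](C)(C)O[C@@H]1C=CC(=O)[C@](CC(=O)OC)([C@H](O[Si](CC)(CC)CC)/C=C(\C)CC=C)C1 | intermediate
17 | methyl 2-[(1R,5S)-5-hydroxy-1-[(1R,2E)-1-hydroxy-3-methylhexa-2,5-dien-1-yl]-2-oxocyclohex-3-en-1-yl]acetate | O[C@@H]1C=CC(=O)[C@](CC(=O)OC)([C@H](O)/C=C(\C)CC=C)C1 | intermediate
18 | (1R,5R,9S)-9-hydroxy-1-[(1E)-2-methylpenta-1,4-dien-1-yl]-2-oxaspiro[4.5]dec-7-ene-3,6-dione | O[C@@H]1C=CC(=O)[C@@]2(CC(=O)O[C@@H]2/C=C(\C)CC=C)C1 | intermediate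
19 | (1R,5R,9S)-1-[(1E)-2-methylpenta-1,4-dien-1-yl]-3,6-dioxo-2-oxaspiro[4.5]dec-7-en-9-yl acetate | CC(=O)O[C@@H]1C=CC(=O)[C@@]2(CC(=O)O[C@@H]2/C=C(\C)CC=C)C1 | intermediate
20 | 2-methylbut-3-en-2-ol | CC(C)(O)C=C | starting material
21 | (1R,5R,9S)-1-[(1E,4E)-6-hydroxy-2,6-dimethylhepta-1,4-dien-1-yl]-3,6-dioxo-2-oxaspiro[4.5]dec-7-en-9-yl acetate | CC(=O)O[C@@H]1C=CC(=O)[C@@]2(CC(=O)O[C@@H]2/C=C(\C)C/C=C/C(C)(C)O)C1 | target

**Step count.** Total: 9 steps. Longest linear sequence: 8 steps (steps 2 to 9, from pent-1-en-4-yne 6 to 21).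

**Steps most likely to fail**

Step 6 (quaternary C5). Enolisation at the crowded tertiary α'-carbon may be slow, so that loss of triethylsilanolate from enolate 15, γ-deprotonation or alkylation on oxygen competes. The face selectivity also rests on two silyloxy groups acting together, and the side-chain one could instead steer the electrophile to the wrong face. The fallback is a chelate-controlled dianion alkylation that sets out from 12 and comes back at 18. Unprotected aldol 12 is treated with LiN(iPr)2 (2.2 equiv, THF, −78 to −40 °C) to give dilithium alkoxide enolate F1, in which lithium bridges the two oxygens and the carbinol oxygen can no longer leave. Bromo ester 14 should then enter anti to the dienyl group of the chelate, which is again the face anti to the ring silyloxy group, to give hydroxy ester F2 as its alkoxide. This should close in the flask to silyl ether lactone F3, and HF·pyridine (THF, 0 °C to rt) then gives 18.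

Step 4 (aldol). Proton transfer from the doubly allylic CH2 of 10 to dienolate 11 may outrun addition, and a loose transition state or retro-aldol equilibration may erode the anti selectivity at C1. The fallback is a Lewis-acid aldol without base that sets out from 5 and comes back at 12. Enone 5 is converted (LiN(iPr)2, Me3SiCl, THF, −78 °C) into silyl dienol ether F4. This is combined with 10 and BF3·OEt2 in CH2Cl2 at −78 °C in a Mukaiyama aldol addition through an open transition state, and aqueous work-up should return 12, still trans across the ring.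

Step 1 (key step). Self-aldol of 2 may outrun the Michael addition to 1, and enolisation of the α-silyloxy aldehyde in 3 before ring closure may erode the enantiomeric purity. The fallback replaces the catalytic Michael addition by an auxiliary-controlled alkylation, makes the same two bonds in separate operations, sets out from 2 and comes back at 5. Aldehyde 2 is condensed with 1-amino-2-(methoxymethyl)pyrrolidine (SAMP or RAMP, whichever enantiomer delivers the S silyloxy carbon in F6) to hydrazone F5. Deprotonation (LiN(iPr)2, THF, −78 °C) and alkylation with 2-(2-bromoethyl)-2-methyl-1,3-dioxolane at −100 °C should give alkylated hydrazone F6 (C9–C10 bond). Its configuration is set by the auxiliary in the usual hydrazone alkylation through an E azaenolate. Ozonolysis (CH2Cl2, −78 °C) releases ketal aldehyde F7. PPTS in wet acetone followed by Bn2NH·CF3CO2H in toluene at 45 °C unmasks keto aldehyde 3, which closes and dehydrates to 5 as in step 1.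

**Further compounds**

F1 | step 6 | dilithium (4S)-4-[(tert-butyldimethylsilyl)oxy]-2-[(1R,2E)-3-methyl-1-oxidohexa-2,5-dien-1-yl]cyclohexa-1,5-dien-1-olate | CC(C)(C)[Si](C)(C)O[C@@H]1C=CC(O[Li])=C([C@H](O[Li])/C=C(\C)CC=C)C1
F2 | step 6 | methyl 2-[(1R,5S)-5-[(tert-butyldimethylsilyl)oxy]-1-[(1R,2E)-1-hydroxy-3-methylhexa-2,5-dien-1-yl]-2-oxocyclohex-3-en-1-yl]acetate | CC(C)(C)[Si](C)(C)O[C@@H]1C=CC(=O)[C@](CC(=O)OC)([C@H](O)/C=C(\C)CC=C)C1
F3 | step 6 | (1R,5R,9S)-9-[(tert-butyldimethylsilyl)oxy]-1-[(1E)-2-methylpenta-1,4-dien-1-yl]-2-oxaspiro[4.5]dec-7-ene-3,6-dione | CC(C)(C)[Si](C)(C)O[C@@H]1C=CC(=O)[C@@]2(CC(=O)O[C@@H]2/C=C(\C)CC=C)C1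
F4 | step 4 | tert-butyldimethyl{[(1S)-4-[(trimethylsilyl)oxy]cyclohexa-2,4-dien-1-yl]oxy}silane | CC(C)(C)[Si](C)(C)O[C@@H]1C=CC(O[Si](C)(C)C)=CC1
F5 | step 1 | N-[(1E)-2-[(tert-butyldimethylsilyl)oxy]ethylidene]-2-(methoxymethyl)pyrrolidin-1-amine (one enantiomer; the SMILES of F5 and F6 omit the configuration of the auxiliary) | COCC1CCCN1/N=C/CO[Si](C)(C)C(C)(C)C
F6 | step 1 | N-[(1E,2S)-2-[(tert-butyldimethylsilyl)oxy]-4-(2-methyl-1,3-dioxolan-2-yl)butylidene]-2-(methoxymethyl)pyrrolidin-1-amine | COCC1CCCN1/N=C/[C@H](CCC2(C)OCCO2)O[Si](C)(C)C(C)(C)C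
F7 | step 1 | (2S)-2-[(tert-butyldimethylsilyl)oxy]-4-(2-methyl-1,3-dioxolan-2-yl)butanal | CC1(CC[C@H](O[Si](C)(C)C(C)(C)C)C=O)OCCO1
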